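**Assumption (one line):** (+)-limonene 1,2-oxide is the commercial cis/trans mixture with (4R) configuration; the target is treated as the enol tautomer given; "ring A" is the phloroglucinol-derived ring; descriptors of the spiro compounds follow spiro[cyclohexane-1,5'-indene] numbering, and the SMILES strings are definitive.

## Retrosynthetic overview

1. 18 ⇒ 15 + 2 × 16: the last C–C bonds are a double C-prenylation of the one free carbon of ring A.
2. 15 ⇒ 13: Markovnikov hydration (C–O) of the exocyclic alkene on the rigid spirocycle sets the cyclohexane carbinol.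
3. 13 ⇒ 11: key C–O bond. The 4-OH is etherified with the allylic alcohol to the eight-membered ether 12, whose [3,3] shift contracts to the spiro cyclohexane and fixes the spiro centre.
4. 11 ⇒ 8 + 9 by reductive alkylation; 8 ⇒ 4 by allylic oxidation, nucleophilic epoxidation (C–O) and reductive epoxide opening.
5. 4 ⇒ 1 by cleavage and aldol ring contraction. Ring order: cyclopentane (from limonene), aromatic ring A attached, transient eight-membered ether, then spiro cyclohexane with dearomatisation of ring A in the same event.

## Route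

Step 1
Reactants: 1 (4R)-limonene 1,2-oxide (cis/trans mixture)
Product: 3 (3R)-6-oxo-3-(prop-1-en-2-yl)heptanal, via limonene-1,2-diol 2 (not isolated)
Conditions: H5IO6 (1.2 equiv), THF/H2O, 0 °C to rt
Reagents that add atoms: water, O
Why: Acidic periodic acid hydrolyses both epoxide diastereomers to the trans-diol and cleaves it in the same flask (glycol cleavage, Malaprade type); the limonene stereocentre is not touched.

Step 2
Reactants: 3 (3R)-6-oxo-3-(prop-1-en-2-yl)heptanal
Product: 4 (5S)-2-methyl-5-(prop-1-en-2-yl)cyclopent-1-ene-1-carbaldehyde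
Conditions: piperidine (0.3 equiv), AcOH (0.3 equiv), toluene, 80 °C, Dean–Stark
Reagents that add atoms: none
Why: The aldehyde enamine adds to the methyl ketone and the adduct dehydrates (intramolecular aldol condensation); the stereocentre carries no acidic hydrogen toward the enal and is retained.

Step 3
Reactants: 4 (5S)-2-methyl-5-(prop-1-en-2-yl)cyclopent-1-ene-1-carbaldehyde
Product: 5 (5S)-5-(3-hydroxyprop-1-en-2-yl)-2-methylcyclopent-1-ene-1-carbaldehyde
Conditions: SeO2 (0.3 equiv), t-BuOOH (2 equiv), CH2Cl2, rt
Reagents that add atoms: selenium dioxide, O=[Se]=O; tert-butyl hydroperoxide, CC(C)(C)OO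
Why: Riley allylic oxidation (ene reaction then [2,3] shift) hydroxylates the methyl group of the electron-rich 1,1-disubstituted alkene, while the electron-poor enal alkene does not react; moderate yield is expected.

Step 4
Reactants: 5 (5S)-5-(3-hydroxyprop-1-en-2-yl)-2-methylcyclopent-1-ene-1-carbaldehyde
Product: 6 (1S,2S,5R)-2-(3-hydroxyprop-1-en-2-yl)-5-methyl-6-oxabicyclo[3.1.0]hexane-1-carbaldehyde
Conditions: 30% H2O2, NaOH (0.2 equiv), MeOH, 0 °C
Reagents that add atoms: hydrogen peroxide, OO
Why: Weitz–Scheffer nucleophilic epoxidation; hydroperoxide adds and ring-closes on the face anti to the neighbouring side chain, which sets the future tertiary carbinol carbon of the cyclopentane.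

Step 5
Reactants: 6 (1S,2S,5R)-2-(3-hydroxyprop-1-en-2-yl)-5-methyl-6-oxabicyclo[3.1.0]hexane-1-carbaldehyde
Product: 8 (1S,2R,5R)-2-hydroxy-5-(3-hydroxyprop-1-en-2-yl)-2-methylcyclopentane-1-carbaldehyde, via formyl epimer 7 (not isolated)
Conditions: SmI2 (2.1 equiv), THF/MeOH, −90 °C; then Et3N (0.2 equiv), CH2Cl2, 0 °C
Reagents that add atoms: none
Why: SmI2 reductive opening of the α,β-epoxy aldehyde (ketyl formation, scission of the α C–O bond) keeps the tertiary C–O bond, and mild base equilibrates the formyl carbon through the enol to the epimer that is trans to both the methyl group and the side chain and cis to the hydroxyl.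

Step 6
Reactants: 8 (1S,2R,5R)-2-hydroxy-5-(3-hydroxyprop-1-en-2-yl)-2-methylcyclopentane-1-carbaldehyde; 9 2,4,6-trihydroxyacetophenone (3 equiv)
Product: 11 1-[2,4,6-trihydroxy-3-({(1S,2R,5R)-2-hydroxy-5-(3-hydroxyprop-1-en-2-yl)-2-methylcyclopentyl}methyl)phenyl]ethan-1-one, via o-quinone methide 10 (not isolated)
Conditions: L-proline (20 mol%), Hantzsch ester (1.2 equiv), EtOH, 40 °C
Reagents that add atoms: none
Why: Organocatalytic three-component reductive alkylation: Knoevenagel-type condensation at one of the two equivalent free ring carbons gives the o-quinone methide, which the Hantzsch ester reduces irreversibly; excess 9 suppresses double alkylation and no stereocentre is formed.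

Step 7
Reactants: 11 1-[2,4,6-trihydroxy-3-({(1S,2R,5R)-2-hydroxy-5-(3-hydroxyprop-1-en-2-yl)-2-methylcyclopentyl}methyl)phenyl]ethan-1-one
Product: 13 (1R,3'R,3a'S,7a'R)-3-acetyl-3',4,6-trihydroxy-3'-methyl-7'-methylidene-octahydrospiro[cyclohexa-3,5-diene-1,5'-indene]-2-one, via eight-membered aryl allyl ether 12 (not isolated)
Conditions: Bu3P=CHCN (1.3 equiv), toluene (0.005 M), 80 °C; then 130 °C, sealed tube
Reagents that add atoms: none
Why: Proposed new method: a Mitsunobu-type phosphorane etherification alkylates the most acidic, non-chelated 4-OH (para to acetyl) and closes the eight-membered aryl 2-methyleneallyl ether 12 (the C–O bond); on heating, the exocyclic CH2 can bond productively only to the alkyl-bearing ortho carbon (the other ortho carbon would give a strained meta-bridged ring), so a transannular aromatic Claisen [3,3] shift contracts the ring to the spiro cyclohexane; the chair–chair bicyclo[3.3.1]-like transition state, with the cyclopentane fused diequatorially, forces the carbon that carried the ether oxygen into the axial position syn to the ring-fusion hydrogen next to the CH2 group, so the regiochemistry of the C–O bond is relayed into the (R) spiro centre, and tautomerisation to the vinylogous acid makes the dearomatisation irreversible; the closest known reactions are aromatic Claisen rearrangements of O-allyl and O-prenyl acylphloroglucinols to dearomatised C-allyl triones and ring-contracting Claisen rearrangements of medium-ring allyl vinyl ethers.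

Step 8
Reactants: 13 (1R,3'R,3a'S,7a'R)-3-acetyl-3',4,6-trihydroxy-3'-methyl-7'-methylidene-octahydrospiro[cyclohexa-3,5-diene-1,5'-indene]-2-one
Product: 15 (1R,3'R,3a'S,7'R,7a'R)-3-acetyl-3',4,6,7'-tetrahydroxy-3',7'-dimethyl-octahydrospiro[cyclohexa-3,5-diene-1,5'-indene]-2-one, via tertiary hydroperoxide 14 (not isolated)
Conditions: Mn(dpm)3 (dpm = 2,2,6,6-tetramethylheptane-3,5-dionate, 10 mol%), PhSiH3 (2 equiv), O2 (1 atm), i-PrOH/CH2Cl2, 0 °C; then PPh3
Reagents that add atoms: dioxygen, O=O
Why: Mukaiyama hydration (hydrogen-atom transfer to the CH2 terminus, O2 capture of the tertiary radical, reduction of the hydroperoxide); the axial ring A carbon and its oxygen lie under one face of the radical, so O2 adds from the other face and gives the equatorial alcohol with the methyl group axial, which is the (R) carbinol.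

Step 9
Reactants: 15 (1R,3'R,3a'S,7'R,7a'R)-3-acetyl-3',4,6,7'-tetrahydroxy-3',7'-dimethyl-octahydrospiro[cyclohexa-3,5-diene-1,5'-indene]-2-one; 16 prenyl bromide (3 equiv)
Product: 18 (1R,3'R,3a'S,7'R,7a'R)-3-acetyl-3',4,7'-trihydroxy-3',7'-dimethyl-5,5-bis(3-methylbut-2-en-1-yl)-octahydrospiro[cyclohex-3-ene-1,5'-indene]-2,6-dione (target), via mono-prenyl trione 17 (not isolated)
Conditions: 10% aq. KOH, 0 °C to rt
Reagents that add atoms: none
Why: Twofold enolate C-alkylation of the only remaining nucleophilic ring carbon (the geminal prenylation used for lupulone-type triones); the tertiary alcohols do not react and no stereocentre is formed or disturbed.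

## Compound list

1 | (4R)-limonene 1,2-oxide (cis/trans mixture) | CC12CC[C@H](CC1O2)C(C)=C | starting material
2 | (1S,2S,4R)-limonene-1,2-diol | C[C@]1(O)CC[C@H](C[C@@H]1O)C(C)=C | intermediate (not isolated)
3 | (3R)-6-oxo-3-(prop-1-en-2-yl)heptanal | O=CC[C@@H](CCC(C)=O)C(C)=C | intermediate
4 | (5S)-2-methyl-5-(prop-1-en-2-yl)cyclopent-1-ene-1-carbaldehyde | O=CC1=C(C)CC[C@H]1C(C)=C | intermediate
5 | (5S)-5-(3-hydroxyprop-1-en-2-yl)-2-methylcyclopent-1-ene-1-carbaldehyde | O=CC1=C(C)CC[C@H]1C(CO)=C | intermediate
6 | (1S,2S,5R)-2-(3-hydroxyprop-1-en-2-yl)-5-methyl-6-oxabicyclo[3.1.0]hexane-1-carbaldehyde (epoxide oxygen anti to the side chain) | O=C[C@@]12O[C@]1(C)CC[C@H]2C(CO)=C | intermediate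
7 | (1R,2R,5R)-2-hydroxy-5-(3-hydroxyprop-1-en-2-yl)-2-methylcyclopentane-1-carbaldehyde (formyl epimer of 8) | O=C[C@H]1[C@](C)(O)CC[C@H]1C(CO)=C | intermediate (not isolated)
8 | (1S,2R,5R)-2-hydroxy-5-(3-hydroxyprop-1-en-2-yl)-2-methylcyclopentane-1-carbaldehyde (formyl cis to OH, trans to side chain) | O=C[C@@H]1[C@](C)(O)CC[C@H]1C(CO)=C | intermediate
9 | 2,4,6-trihydroxyacetophenone | CC(=O)c1c(O)cc(O)cc1O | starting material
10 | o-quinone methide from 8 and 9 (alkylidene at the ring carbon between two oxygens) | CC(=O)C1=C(O)C=C(O)C(=C[C@@H]2[C@](C)(O)CC[C@H]2C(CO)=C)C1=O | intermediate (not isolated)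
11 | 1-[2,4,6-trihydroxy-3-({(1S,2R,5R)-2-hydroxy-5-(3-hydroxyprop-1-en-2-yl)-2-methylcyclopentyl}methyl)phenyl]ethan-1-one | CC(=O)c1c(O)cc(O)c(C[C@@H]2[C@](C)(O)CC[C@H]2C(CO)=C)c1O | intermediate
12 | eight-membered cyclic 4-O-aryl 2-methyleneallyl ether of 11 (ArO–CH2–C(=CH2)–CH–CH–CH2–Ar ring) | CC(=O)c1c(O)cc2c(C[C@@H]3[C@](C)(O)CC[C@H]3C(=C)CO2)c1O | intermediate (not isolated)
13 | (1R,3'R,3a'S,7a'R)-3-acetyl-3',4,6-trihydroxy-3'-methyl-7'-methylidene-octahydrospiro[cyclohexa-3,5-diene-1,5'-indene]-2-one | CC(=O)C1=C(O)C=C(O)[C@]2(C[C@H]3[C@@H](CC[C@@]3(C)O)C(=C)C2)C1=O | intermediate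
14 | 7'-hydroperoxy analogue of 15 (tertiary hydroperoxide) | CC(=O)C1=C(O)C=C(O)[C@]2(C[C@H]3[C@@H](CC[C@@]3(C)O)[C@](C)(OO)C2)C1=O | intermediate (not isolated)
15 | (1R,3'R,3a'S,7'R,7a'R)-3-acetyl-3',4,6,7'-tetrahydroxy-3',7'-dimethyl-octahydrospiro[cyclohexa-3,5-diene-1,5'-indene]-2-one | CC(=O)C1=C(O)C=C(O)[C@]2(C[C@H]3[C@@H](CC[C@@]3(C)O)[C@](C)(O)C2)C1=O | intermediate
16 | prenyl bromide (1-bromo-3-methylbut-2-ene) | CC(C)=CCBr | starting material
17 | 5-mono-prenyl derivative of 15 | CC(=O)C1=C(O)C(CC=C(C)C)=C(O)[C@]2(C[C@H]3[C@@H](CC[C@@]3(C)O)[C@](C)(O)C2)C1=O | intermediate (not isolated)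
18 | (1R,3'R,3a'S,7'R,7a'R)-3-acetyl-3',4,7'-trihydroxy-3',7'-dimethyl-5,5-bis(3-methylbut-2-en-1-yl)-octahydrospiro[cyclohex-3-ene-1,5'-indene]-2,6-dione (CNP0266834.2) | CC(=O)C1=C(O)C(CC=C(C)C)(CC=C(C)C)C(=O)[C@]2(C[C@H]3[C@@H](CC[C@@]3(C)O)[C@](C)(O)C2)C1=O | target

## Step count and risks

Total steps: 9. Longest linear sequence: 9 (from 1); 9 and 16 are used as purchased.

The three steps most likely to fail:

Step 7 is the new tandem etherification and Claisen ring contraction. It can fail through etherification at the 2-OH instead of the 4-OH (which would give the spiro epimer), through oligomer formation, or through a Claisen barrier above the temperature the material tolerates. The fallback uses known chemistry and sets out from 11. The free allylic alcohol is cyclised directly at carbon by an intramolecular Tsuji–Trost allylic dearomatisation with Pd2(dba)3 (zerovalent palladium) and a DACH-phenyl Trost ligand in THF at 50 °C. Both ligand enantiomers are screened for the one that favours the (R) spiro epimer, the epimers are separated on silica, and the route is rejoined at 13; no new compound is made (F0).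

Step 8 can fail through attack of O2 on the electron-rich enol CH of ring A or through poor facial selectivity. The fallback sets out from 13. An oxygen-free hydrogen-atom-transfer hydrofunctionalisation with Fe2(C2O4)3 (trivalent iron), NaBH4 and TEMPO in EtOH/H2O at 0 °C traps the tertiary radical from the open face as the alkoxyamine (TEMPO ether) F1. Zn in AcOH then cleaves the N–O bond and the route is rejoined at 15.

Step 9 can fail through O-prenylation, incomplete second alkylation and poor mass balance on the most valuable intermediate. The fallback sets out from 15. A double Tsuji–Trost C-allylation with allyl acetate, Et3N and Pd(PPh3)4 (zerovalent palladium) in THF gives the geminal diallyl trione F2. Cross-metathesis with 2-methyl-2-butene and second-generation Grubbs catalyst at 40 °C turns both allyl groups into prenyl groups and arrives at 18.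

## Further compounds

F0 | step 7 | none | none
F1 | step 8 | 7'-O-(2,2,6,6-tetramethylpiperidin-1-yl) ether of 15 (TEMPO ether) | CC(=O)C1=C(O)C=C(O)[C@]2(C[C@H]3[C@@H](CC[C@@]3(C)O)[C@](C)(ON4C(C)(C)CCCC4(C)C)C2)C1=O
F2 | step 9 | 5,5-diallyl analogue of 18 (geminal diallyl trione) | CC(=O)C1=C(O)C(CC=C)(CC=C)C(=O)[C@]2(C[C@H]3[C@@H](CC[C@@]3(C)O)[C@](C)(O)C2)C1=O
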